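**Strategy.** The target consists of two identical 1,4-benzoquinone rings A and A' (C1=O, C2–OH, C3–chain, C4=O, C5–OMe, C6–Me) joined C3 to C3 by an unbranched tether C1'–C13'. The tether has an odd carbon count and a mirror plane through C7'. It is therefore cut at C2'–C3' and C11'–C12' into one nine-carbon dibromide and two arylethyl nucleophiles. One two-directional alkyl–alkyl Suzuki–Miyaura coupling makes both bonds and completes the carbon framework. Its precursor is a B-(2-arylethyl)-9-BBN. Its locally symmetric 3,5-dimethoxy-4-methylphenyl group already holds the C1 and C5 oxygens and the C6 methyl, which leaves only regiochemically unambiguous oxidation at C4 and C2.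

Key step: step 3

Remark: atom labels follow the numbering above. In steps 4 to 7 the two rings are insulated by thirteen methylenes and react by the same equation, so each step is written for the doubly converted product.

**Step 1**
Reactants: 1 3,5-dimethoxy-4-methylbenzaldehyde; 2 methyltriphenylphosphonium bromide
Product: 4 5-ethenyl-1,3-dimethoxy-2-methylbenzene (3,5-dimethoxy-4-methylstyrene), via methylidenetriphenylphosphorane 3 (not isolated)
Conditions: KOtBu, THF, 0 °C to rt
Reagents that add atoms: methyltriphenylphosphonium bromide 2, [Br-].C[P+](c1ccccc1)(c1ccccc1)c1ccccc1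
Why: Wittig methylenation, in which the non-stabilised ylide 3 adds to the unhindered, non-enolisable aryl aldehyde and the oxaphosphetane collapses to the terminal alkene, driven by P=O formation, with no stereocentre created.

**Step 2**
Reactants: 4 3,5-dimethoxy-4-methylstyrene (slight excess); 5 9-borabicyclo[3.3.1]nonane
Product: 6 B-[2-(3,5-dimethoxy-4-methylphenyl)ethyl]-9-borabicyclo[3.3.1]nonane
Conditions: 9-BBN (0.5 M in THF), 0 °C to rt; volatiles removed under argon, air-sensitive oil kept under argon
Reagents that add atoms: 9-borabicyclo[3.3.1]nonane 5, B1C2CCCC1CCC2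
Why: Anti-Markovnikov hydroboration, in which the bulky dialkylborane places boron on the terminal carbon of the styrene by four-centre syn addition, and the small excess of 4 ensures that no B–H bond is carried into step 3.

**Step 3**
Reactants: 6 B-[2-(3,5-dimethoxy-4-methylphenyl)ethyl]-9-borabicyclo[3.3.1]nonane (2.5 equiv); 7 1,9-dibromononane
Product: 9 1,13-bis(3,5-dimethoxy-4-methylphenyl)tridecane, via 5-(11-bromoundecyl)-1,3-dimethoxy-2-methylbenzene 8 (not isolated)
Conditions: Pd(OAc)2 (8 mol %), PCy3 (16 mol %), K3PO4·H2O (2.6 equiv), THF, rt, argon; filtration through SiO2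
Reagents that add atoms: 1,9-dibromononane 7, BrCCCCCCCCCBr
Why: Zerovalent palladium ligated by PCy3, formed in situ from Pd(OAc)2, enters a primary C–Br bond of 7 by SN2-type oxidative addition, hydroxide from K3PO4·H2O turns 6 into its ate complex, which passes the arylethyl group to the divalent alkylpalladium bromide, and reductive elimination forms C2'–C3' to give bromide 8, which runs through the same cycle at its other end to form C11'–C12'. The closest known reaction type is the room-temperature B-alkyl Suzuki–Miyaura coupling of unactivated primary alkyl bromides bearing β-hydrogens with B-alkyl-9-BBN reagents under a palladium trialkylphosphine catalyst, applied here to both termini of one α,ω-dibromide. No ring is closed and no stereocentre is created. The step needs C–C reductive elimination to outpace β-hydride elimination from either alkyl group on divalent palladium, which the bulky, strongly donating PCy3 secures, and it needs transfer of the exocyclic group only, which the substrate secures because that B–C bond is primary while the two bicyclic B–C bonds are secondary and hindered. Nine methylenes keep the two C–Br ends independent, so the excess of 6 should carry 8 on to 9, and the aryl methyl ethers are inert spectators.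

**Step 4**
Reactants: 9 1,13-bis(3,5-dimethoxy-4-methylphenyl)tridecane
Product: 10 5,5'-(tridecane-1,13-diyl)bis(3-methoxy-2-methylphenol)
Conditions: NaSEt (6 equiv), DMF, 140 °C; then 1 M HCl
Reagents that add atoms: none
Why: Nucleophilic aryl methyl ether cleavage (SN2 attack of thiolate on the O–CH3 carbon), in which the two methoxy groups of each ring are equivalent and the phenoxide left by the first cleavage makes the second aryloxide a much poorer leaving group, so each ring should stop at the mono-phenol.

**Step 5**
Reactants: 10 5,5'-(tridecane-1,13-diyl)bis(3-methoxy-2-methylphenol)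
Product: 11 5,5'-(tridecane-1,13-diyl)bis(3-methoxy-2-methylcyclohexa-2,5-diene-1,4-dione)
Conditions: (KSO3)2NO (5 equiv), KH2PO4, acetone/H2O, rt
Reagents that add atoms: dipotassium nitrosodisulfonate, [K+].[K+].[O]N(S(=O)(=O)[O-])S(=O)(=O)[O-]
Why: Teuber oxidation, in which one nitrosodisulfonate radical removes the phenolic hydrogen and a second delivers oxygen to the free para position C4, a pattern well established for 3-methoxy-5-alkylphenols, giving the para-quinone with carbonyls at C1 and C4.

**Step 6**
Reactants: 11 5,5'-(tridecane-1,13-diyl)bis(3-methoxy-2-methylcyclohexa-2,5-diene-1,4-dione)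
Product: 12 1,1'-(tridecane-1,13-diyl)bis(3-methoxy-4-methyl-7-oxabicyclo[4.1.0]hept-3-ene-2,5-dione)
Conditions: 30% H2O2, Na2CO3, THF/H2O, 0 °C, short contact; pH 7 buffer quench
Reagents that add atoms: hydrogen peroxide, OO
Why: Weitz–Scheffer nucleophilic epoxidation, in which hydroperoxide adds to the unsubstituted C2 of the more electrophilic C2=C3 bond while C5=C6 is tetrasubstituted and deactivated as a vinylogous ester; each oxirane is necessarily cis-fused and forms without facial bias, and the resulting racemic and meso forms do not matter because step 7 erases all four stereocentres.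

**Step 7**
Reactants: 12 1,1'-(tridecane-1,13-diyl)bis(3-methoxy-4-methyl-7-oxabicyclo[4.1.0]hept-3-ene-2,5-dione)
Product: 13 3,3'-(tridecane-1,13-diyl)bis(2-hydroxy-5-methoxy-6-methylcyclohexa-2,5-diene-1,4-dione) (target)
Conditions: H2SO4 on SiO2, CH2Cl2, rt
Reagents that add atoms: none
Why: Acid-catalysed epoxyquinone to hydroxyquinone isomerisation, in which enolisation with loss of the C2 hydrogen opens the C3–O bond so that oxygen stays on C2 and the conjugated quinone is restored, while the peroxide-free, water-poor medium spares the C5 vinylogous methyl ester.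

**Compound list**
1 | 3,5-dimethoxy-4-methylbenzaldehyde | COc1cc(C=O)cc(OC)c1C | starting material
2 | methyltriphenylphosphonium bromide | [Br-].C[P+](c1ccccc1)(c1ccccc1)c1ccccc1 | starting material
3 | methylidenetriphenylphosphorane | C=P(c1ccccc1)(c1ccccc1)c1ccccc1 | intermediate
4 | 5-ethenyl-1,3-dimethoxy-2-methylbenzene | C=Cc1cc(OC)c(C)c(OC)c1 | intermediate
5 | 9-borabicyclo[3.3.1]nonane | B1C2CCCC1CCC2 | starting material
6 | B-[2-(3,5-dimethoxy-4-methylphenyl)ethyl]-9-borabicyclo[3.3.1]nonane | COc1cc(CCB2C3CCCC2CCC3)cc(OC)c1C | intermediate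
7 | 1,9-dibromononane | BrCCCCCCCCCBr | starting material
8 | 5-(11-bromoundecyl)-1,3-dimethoxy-2-methylbenzene | COc1cc(CCCCCCCCCCCBr)cc(OC)c1C | intermediate
9 | 1,13-bis(3,5-dimethoxy-4-methylphenyl)tridecane | COc1cc(CCCCCCCCCCCCCc2cc(OC)c(C)c(OC)c2)cc(OC)c1C | intermediate
10 | 5,5'-(tridecane-1,13-diyl)bis(3-methoxy-2-methylphenol) | COc1cc(CCCCCCCCCCCCCc2cc(O)c(C)c(OC)c2)cc(O)c1C | intermediate
11 | 5,5'-(tridecane-1,13-diyl)bis(3-methoxy-2-methylcyclohexa-2,5-diene-1,4-dione) | COC1=C(C)C(=O)C=C(CCCCCCCCCCCCCC2=CC(=O)C(C)=C(OC)C2=O)C1=O | intermediate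
12 | 1,1'-(tridecane-1,13-diyl)bis(3-methoxy-4-methyl-7-oxabicyclo[4.1.0]hept-3-ene-2,5-dione), cis-fused oxiranes, racemic and meso forms together | COC1=C(C)C(=O)C2OC2(CCCCCCCCCCCCCC34OC3C(=O)C(C)=C(OC)C4=O)C1=O | intermediate
13 | 3,3'-(tridecane-1,13-diyl)bis(2-hydroxy-5-methoxy-6-methylcyclohexa-2,5-diene-1,4-dione) | COC1=C(C)C(=O)C(O)=C(CCCCCCCCCCCCCC2=C(O)C(=O)C(C)=C(OC)C2=O)C1=O | target

Total step count: 7. Longest linear sequence: 7 steps (1 to 13).

**Steps most likely to fail**

1. **Step 3.**
   - Risk: Reductive elimination may lose out to β-hydride elimination, since the transferred arylethyl group has benzylic β-hydrogens. Conversion may also stall after the first C–C bond, which would leave a mixture that is hard to separate.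
   - Fallback (sets out from 1, returns at 9): the tether is divided 1+11+1 and built by olefination. 1,11-Dibromoundecane and PPh3 (DMF, 120 °C) should give undecane-1,11-diylbis(triphenylphosphonium) dibromide F1. KN(SiMe3)2 (THF, −78 to 0 °C) converts it into undecane-1,11-diylidenebis(triphenylphosphorane) F2. This condenses with two equivalents of 1 in a double Wittig reaction to give (1Z,12Z)-1,13-bis(3,5-dimethoxy-4-methylphenyl)trideca-1,12-diene F3, whose alkene geometry is of no consequence. Hydrogenation (H2, Pd/C, EtOAc) then gives 9.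

2. **Step 6.**
   - Risk: Hydroperoxide or hydroxide may attack the methoxy-bearing C5, with loss of the methyl ether by addition–elimination. Premature base-induced opening of the oxirane would expose the hydroxyquinone anion to oxidative ring degradation by excess peroxide.
   - Fallback (sets out from 11, returns at 13, and also replaces step 7): oxygen is brought to C2 as acetate under acid. In the Thiele–Winter acetoxylation (Ac2O, cat. H2SO4 or BF3·OEt2, rt), C2 is the only open position, so it should give 1,13-bis(2,3,6-triacetoxy-5-methoxy-4-methylphenyl)tridecane F4. Methanolysis (K2CO3, MeOH, argon) frees 1,13-bis(2,3,6-trihydroxy-5-methoxy-4-methylphenyl)tridecane F5, which should autoxidise to 13 once air is admitted. Methanol as solvent makes any exchange at C5 degenerate.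

3. **Step 5.**
   - Risk: Poor contact between the lipophilic bis-phenol and the water-soluble oxidant may slow the oxidation. Phenoxyl radical coupling or ortho oxidation at C2 could then compete, and both rings must be converted.
   - Fallback (sets out from 9, returns at 11, and also replaces step 4): the C4 oxygen is installed by formylation and aryl migration, and the quinone is released by oxidative demethylation. Vilsmeier–Haack formylation (POCl3, DMF, 0 to 80 °C) at one of the two equivalent ring CH positions should give 6,6'-(tridecane-1,13-diyl)bis(2,4-dimethoxy-3-methylbenzaldehyde) F6. Baeyer–Villiger oxidation (mCPBA, CH2Cl2) gives 1,13-bis(2-formyloxy-3,5-dimethoxy-4-methylphenyl)tridecane F7. K2CO3 in MeOH frees 6,6'-(tridecane-1,13-diyl)bis(2,4-dimethoxy-3-methylphenol) F8. (NH4)2Ce(NO3)6 (MeCN/H2O, 0 °C) then oxidises the para-methoxyphenol pair C4–OH/C1–OMe with loss of methanol and gives 11.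

**Further compounds**
F1 | step 3 | undecane-1,11-diylbis(triphenylphosphonium) dibromide | [Br-].[Br-].c1ccccc1[P+](c1ccccc1)(c1ccccc1)CCCCCCCCCCC[P+](c1ccccc1)(c1ccccc1)c1ccccc1
F2 | step 3 | undecane-1,11-diylidenebis(triphenylphosphorane) | c1ccccc1P(c1ccccc1)(c1ccccc1)=CCCCCCCCCCC=P(c1ccccc1)(c1ccccc1)c1ccccc1
F3 | step 3 | (1Z,12Z)-1,13-bis(3,5-dimethoxy-4-methylphenyl)trideca-1,12-diene | COc1cc(/C=C\CCCCCCCCC/C=C\c2cc(OC)c(C)c(OC)c2)cc(OC)c1C
F4 | step 6 | 1,13-bis(2,3,6-triacetoxy-5-methoxy-4-methylphenyl)tridecane | COc1c(C)c(OC(C)=O)c(OC(C)=O)c(CCCCCCCCCCCCCc2c(OC(C)=O)c(OC(C)=O)c(C)c(OC)c2OC(C)=O)c1OC(C)=O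
F5 | step 6 | 1,13-bis(2,3,6-trihydroxy-5-methoxy-4-methylphenyl)tridecane | COc1c(C)c(O)c(O)c(CCCCCCCCCCCCCc2c(O)c(O)c(C)c(OC)c2O)c1O
F6 | step 5 | 6,6'-(tridecane-1,13-diyl)bis(2,4-dimethoxy-3-methylbenzaldehyde) | COc1cc(CCCCCCCCCCCCCc2cc(OC)c(C)c(OC)c2C=O)c(C=O)c(OC)c1C
F7 | step 5 | 1,13-bis(2-formyloxy-3,5-dimethoxy-4-methylphenyl)tridecane | COc1cc(CCCCCCCCCCCCCc2cc(OC)c(C)c(OC)c2OC=O)c(OC=O)c(OC)c1C
F8 | step 5 | 6,6'-(tridecane-1,13-diyl)bis(2,4-dimethoxy-3-methylphenol) | COc1cc(CCCCCCCCCCCCCc2cc(OC)c(C)c(OC)c2O)c(O)c(OC)c1C
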